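**Assumption:** all bicyclic compounds are cited with the locants of the target tetralin (C1 carries the CH2O carbon, C4 the side chain, C6 the carboxyl carbon, C8 the phenol oxygen), even where systematic rules would renumber. The target is read as (1R,4S) with an (S) side-chain carbon, i.e. 1,4-trans.

## Retrosynthetic overview

1. Target ⇐ PMB ether/acetate/ester adjustments ⇐ trans-1,4 alcohol 23 ⇐ enal 19 by conjugate reduction and thermodynamic epimerisation at C1.
2. 19 ⇐ intramolecular aldol condensation (C1–C2 bond) of dialdehyde 18; this is the only ring-forming step, the benzene ring is bought.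
3. 18 ⇐ hydroxy aldehyde 17 ⇐ Rh-catalysed asymmetric 1,4-addition joining arylboronate 9 and enal 16 (sets C4).
4. 9 ⇐ methyl 4-bromo-3,5-dimethoxybenzoate (Negishi coupling, lactone desymmetrisation of the two phenols); 16 ⇐ geraniol (asymmetric hydrogenation sets the side-chain centre, one-carbon homologation, dehydrogenation).

## Route

### Arene fragment

Step 1
Reactants: 1 methyl 4-bromo-3,5-dimethoxybenzoate; 2 (2-tert-butoxy-2-oxoethyl)zinc chloride
Product: 3 methyl 4-(2-tert-butoxy-2-oxoethyl)-3,5-dimethoxybenzoate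
Conditions: Pd2(dba)3 (1 mol %), XPhos (4 mol %), THF, 65 °C
Reagents that add atoms: none
Why: Negishi coupling of the Reformatsky-type zinc enolate with the ester-activated aryl bromide installs the two-carbon arm between the methoxy groups, and the organozinc tolerates both esters.

Step 2
Reactants: 3 methyl 4-(2-tert-butoxy-2-oxoethyl)-3,5-dimethoxybenzoate
Product: 5 methyl 4-hydroxy-2-oxo-2,3-dihydro-1-benzofuran-6-carboxylate, via dihydroxy acid 4 (not isolated)
Conditions: BBr3 (4 equiv), CH2Cl2, −78→0 °C; H2O; then TsOH (5 mol %), toluene, 80 °C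
Reagents that add atoms: none
Why: Lewis-acid ether cleavage frees both phenols and the tert-butyl ester, and acid-catalysed lactonisation onto one of the two equivalent phenols desymmetrises the ring; the methyl benzoate survives at ≤0 °C.

Step 3
Reactants: 5 methyl 4-hydroxy-2-oxo-2,3-dihydro-1-benzofuran-6-carboxylate
Product: 6 methyl 2-oxo-4-{[(trifluoromethyl)sulfonyl]oxy}-2,3-dihydro-1-benzofuran-6-carboxylate
Conditions: Tf2O (1.1 equiv), pyridine (2 equiv), CH2Cl2, −20→0 °C
Reagents that add atoms: trifluoromethanesulfonic anhydride, O=S(=O)(OS(=O)(=O)C(F)(F)F)C(F)(F)F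
Why: O-sulfonylation of the remaining phenol turns it into the cross-coupling handle; pyridine is too weak a base to enolise the lactone.

Step 4
Reactants: 6 methyl 2-oxo-4-{[(trifluoromethyl)sulfonyl]oxy}-2,3-dihydro-1-benzofuran-6-carboxylate
Product: 7 methyl 3-hydroxy-4-(2-hydroxyethyl)-5-{[(trifluoromethyl)sulfonyl]oxy}benzoate
Conditions: LiBH4 (1.5 equiv), THF, 0 °C; aq NH4Cl
Reagents that add atoms: none
Why: Chemoselective hydride reduction: the aryl-ester lactone is far more electrophilic than the methyl benzoate, so it alone is reduced, releasing the phenol and the 2-hydroxyethyl arm.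

Step 5
Reactants: 7 methyl 3-hydroxy-4-(2-hydroxyethyl)-5-{[(trifluoromethyl)sulfonyl]oxy}benzoate
Product: 8 methyl 4-(2-hydroxyethyl)-3-[(4-methoxybenzyl)oxy]-5-{[(trifluoromethyl)sulfonyl]oxy}benzoate
Conditions: PMBCl (1.1 equiv), K2CO3 (1.5 equiv), DMF, rt
Reagents that add atoms: 4-methoxybenzyl chloride, COc1ccc(CCl)cc1
Why: Williamson etherification; K2CO3 deprotonates only the acidic phenol, so the primary alcohol stays free.

Step 6
Reactants: 8 methyl 4-(2-hydroxyethyl)-3-[(4-methoxybenzyl)oxy]-5-{[(trifluoromethyl)sulfonyl]oxy}benzoate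
Product: 9 methyl 4-(2-hydroxyethyl)-3-[(4-methoxybenzyl)oxy]-5-(4,4,5,5-tetramethyl-1,3,2-dioxaborolan-2-yl)benzoate
Conditions: B2pin2 (1.2 equiv), Pd(dppf)Cl2 (3 mol %), KOAc (3 equiv), dioxane, 85 °C
Reagents that add atoms: bis(pinacolato)diboron, CC1(C)OB(OC1(C)C)B1OC(C)(C)C(C)(C)O1
Why: Miyaura borylation of the aryl triflate under weak base tolerates the ester, ether and free alcohol (the product may sit partly as its cyclic hemiboronate, which is equally competent).

### Side-chain fragment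

Step 7
Reactants: 10 geraniol
Product: 11 (S)-citronellol
Conditions: H2 (30 atm), Ru(OAc)2[(R)-BINAP] (0.1 mol %), MeOH, 20 °C
Reagents that add atoms: none
Why: Noyori asymmetric hydrogenation of the allylic alcohol; the (R)-BINAP–Ru catalyst on the E-alkene gives the (S) centre (the future side-chain stereocentre) and leaves the remote trisubstituted alkene untouched.

Step 8
Reactants: 11 (S)-citronellol
Product: 12 (S)-citronellal
Conditions: TEMPO (10 mol %), PhI(OAc)2 (1.1 equiv), CH2Cl2, rt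
Reagents that add atoms: none
Why: TEMPO/hypervalent-iodine oxidation stops at the aldehyde and does not touch the alkene or the β-stereocentre.

Step 9
Reactants: 12 (S)-citronellal
Product: 13 (4S)-1-methoxy-4,8-dimethylnona-1,7-diene (E/Z mixture)
Conditions: Ph3P(CH2OMe)Cl (1.3 equiv), KOtBu (1.25 equiv), THF, 0 °C→rt
Reagents that add atoms: (methoxymethyl)triphenylphosphonium chloride, COC[P+](c1ccccc1)(c1ccccc1)c1ccccc1.[Cl-]
Why: Wittig methoxymethylenation adds the one carbon that becomes C2 of the tetralin.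

Step 10
Reactants: 13 (4S)-1-methoxy-4,8-dimethylnona-1,7-diene
Product: 14 (4S)-4,8-dimethylnon-7-enal
Conditions: 1 M HCl, THF, rt
Reagents that add atoms: water, O
Why: Mild enol-ether hydrolysis gives the homologated aldehyde; the homologue cannot undergo the facile ene cyclisation of citronellal.

Step 11
Reactants: 14 (4S)-4,8-dimethylnon-7-enal
Product: 15 trimethyl{[(4S)-4,8-dimethylnona-1,7-dien-1-yl]oxy}silane (E/Z mixture)
Conditions: TMSOTf (1.2 equiv), Et3N (1.5 equiv), CH2Cl2, 0 °C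
Reagents that add atoms: trimethylsilyl trifluoromethanesulfonate, C[Si](C)(C)OS(=O)(=O)C(F)(F)F
Why: Soft enolisation/O-silylation gives the aldehyde silyl enol ether needed for regiodefined dehydrogenation.

Step 12
Reactants: 15 trimethyl{[(4S)-4,8-dimethylnona-1,7-dien-1-yl]oxy}silane
Product: 16 (2E,4S)-4,8-dimethylnona-2,7-dienal
Conditions: Pd(OAc)2 (10 mol %), O2 (1 atm), DMSO, rt
Reagents that add atoms: none
Why: Saegusa–Ito oxidation (Pd enolate, β-hydride elimination) gives the (E)-enal without touching the γ-stereocentre.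

### Union, ring closure and end game

Step 13
Reactants: 9 methyl 4-(2-hydroxyethyl)-3-[(4-methoxybenzyl)oxy]-5-(4,4,5,5-tetramethyl-1,3,2-dioxaborolan-2-yl)benzoate; 16 (2E,4S)-4,8-dimethylnona-2,7-dienal
Product: 17 methyl 3-[(3S,4S)-4,8-dimethyl-1-oxonon-7-en-3-yl]-4-(2-hydroxyethyl)-5-[(4-methoxybenzyl)oxy]benzoate
Conditions: [RhCl(C2H4)2]2 (2.5 mol %), (S,S)-Ph-bod* (5.5 mol %), aq KOH (0.3 equiv), dioxane/H2O 10:1, 40 °C
Reagents that add atoms: none
Why: Hayashi–Miyaura Rh-catalysed asymmetric 1,4-addition; the chiral diene–Rh–aryl species must add to the Re face of C3 of the enal (catalyst control) to give the (S) benzylic centre C4, and diene ligands suppress 1,2-addition. The (S,S) ligand hand is my prediction and should be confirmed on a model enal.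

Step 14
Reactants: 17 methyl 3-[(3S,4S)-4,8-dimethyl-1-oxonon-7-en-3-yl]-4-(2-hydroxyethyl)-5-[(4-methoxybenzyl)oxy]benzoate
Product: 19 methyl (4S)-1-formyl-8-[(4-methoxybenzyl)oxy]-4-[(2S)-6-methylhept-5-en-2-yl]-3,4-dihydronaphthalene-6-carboxylate, via dialdehyde 18 (not isolated)
Conditions: Dess–Martin periodinane (1.3 equiv), CH2Cl2, 0 °C→rt; then Bn2NH·TFA (20 mol %), toluene, 50 °C
Reagents that add atoms: none
Why: Dess–Martin oxidation gives the labile arylacetaldehyde, whose enamine (formed far more readily than that of the alkyl aldehyde) attacks the side-chain aldehyde in an amine-catalysed intramolecular aldol condensation (6-enolexo), and dehydration to the arene-conjugated enal closes the carbocycle.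

Step 15
Reactants: 19 methyl (4S)-1-formyl-8-[(4-methoxybenzyl)oxy]-4-[(2S)-6-methylhept-5-en-2-yl]-3,4-dihydronaphthalene-6-carboxylate
Product: 23 methyl (1R,4S)-1-(hydroxymethyl)-8-[(4-methoxybenzyl)oxy]-4-[(2S)-6-methylhept-5-en-2-yl]-1,2,3,4-tetrahydronaphthalene-6-carboxylate, via triethylsilyl enol ether 20 (not isolated), via cis aldehyde 21 (not isolated), via trans aldehyde 22 (not isolated)
Conditions: Et3SiH (1.5 equiv), RhCl(PPh3)3 (2 mol %), toluene, 50 °C; then K2CO3 (0.3 equiv), MeOH, rt, 2 h; then NaBH4, 0 °C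
Reagents that add atoms: none
Why: Rh-catalysed 1,4-hydrosilylation reduces only the conjugated enal; methanolysis gives the α-aryl aldehyde, which epimerises through its enol to the trans isomer (CHO and side chain both pseudoaxial, avoiding peri strain with O-PMB and H-5; I expect only about 5:1), and NaBH4 then fixes C1 as R; the minor cis alcohol is removed by chromatography.

Step 16
Reactants: 23 methyl (1R,4S)-1-(hydroxymethyl)-8-[(4-methoxybenzyl)oxy]-4-[(2S)-6-methylhept-5-en-2-yl]-1,2,3,4-tetrahydronaphthalene-6-carboxylate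
Product: 24 (1R,4S)-1-(hydroxymethyl)-8-[(4-methoxybenzyl)oxy]-4-[(2S)-6-methylhept-5-en-2-yl]-1,2,3,4-tetrahydronaphthalene-6-carboxylic acid
Conditions: LiOH (3 equiv), THF/MeOH/H2O, rt; 1 M HCl
Reagents that add atoms: lithium hydroxide, [Li+].[OH-]
Why: Saponification of the only ester, done before the acetate is introduced so that the acetate never meets hydroxide.

Step 17
Reactants: 24 (1R,4S)-1-(hydroxymethyl)-8-[(4-methoxybenzyl)oxy]-4-[(2S)-6-methylhept-5-en-2-yl]-1,2,3,4-tetrahydronaphthalene-6-carboxylic acid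
Product: 26 (1R,4S)-1-(acetoxymethyl)-8-[(4-methoxybenzyl)oxy]-4-[(2S)-6-methylhept-5-en-2-yl]-1,2,3,4-tetrahydronaphthalene-6-carboxylic acid, via mixed anhydride 25 (not isolated)
Conditions: Ac2O (3 equiv), pyridine, DMAP (5 mol %), CH2Cl2, 0 °C→rt; then H2O, rt
Reagents that add atoms: acetic anhydride, CC(=O)OC(C)=O
Why: DMAP-catalysed O-acetylation of the only free hydroxyl (the phenol is still a PMB ether); the aroyl–acetyl mixed anhydride formed at the acid is hydrolysed back to the acid by the water quench.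

Step 18
Reactants: 26 (1R,4S)-1-(acetoxymethyl)-8-[(4-methoxybenzyl)oxy]-4-[(2S)-6-methylhept-5-en-2-yl]-1,2,3,4-tetrahydronaphthalene-6-carboxylic acid
Product: 27 [(1R,4S)-6-carboxy-8-hydroxy-4-[(2S)-6-methylhept-5-en-2-yl]-1,2,3,4-tetrahydronaphthalen-1-yl]methyl acetate (target)
Conditions: DDQ (1.3 equiv), CH2Cl2/pH 7 buffer 10:1, 0 °C→rt
Reagents that add atoms: none
Why: Oxidative PMB-ether cleavage under neutral conditions spares the acetate, the acid and the acid-sensitive trisubstituted alkene.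

## Compound list

1 | methyl 4-bromo-3,5-dimethoxybenzoate | COC(=O)c1cc(OC)c(Br)c(OC)c1 | starting material
2 | (2-tert-butoxy-2-oxoethyl)zinc chloride (commercial ether solution) | CC(C)(C)OC(=O)C[Zn]Cl | starting material
3 | methyl 4-(2-tert-butoxy-2-oxoethyl)-3,5-dimethoxybenzoate | COC(=O)c1cc(OC)c(CC(=O)OC(C)(C)C)c(OC)c1 | intermediate
4 | 2-[2,6-dihydroxy-4-(methoxycarbonyl)phenyl]acetic acid | COC(=O)c1cc(O)c(CC(=O)O)c(O)c1 | intermediate (not isolated)
5 | methyl 4-hydroxy-2-oxo-2,3-dihydro-1-benzofuran-6-carboxylate | COC(=O)c1cc(O)c2CC(=O)Oc2c1 | intermediate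
6 | methyl 2-oxo-4-{[(trifluoromethyl)sulfonyl]oxy}-2,3-dihydro-1-benzofuran-6-carboxylate | COC(=O)c1cc(OS(=O)(=O)C(F)(F)F)c2CC(=O)Oc2c1 | intermediate
7 | methyl 3-hydroxy-4-(2-hydroxyethyl)-5-{[(trifluoromethyl)sulfonyl]oxy}benzoate | COC(=O)c1cc(O)c(CCO)c(OS(=O)(=O)C(F)(F)F)c1 | intermediate
8 | methyl 4-(2-hydroxyethyl)-3-[(4-methoxybenzyl)oxy]-5-{[(trifluoromethyl)sulfonyl]oxy}benzoate | COC(=O)c1cc(OCc2ccc(OC)cc2)c(CCO)c(OS(=O)(=O)C(F)(F)F)c1 | intermediate
9 | methyl 4-(2-hydroxyethyl)-3-[(4-methoxybenzyl)oxy]-5-(4,4,5,5-tetramethyl-1,3,2-dioxaborolan-2-yl)benzoate | COC(=O)c1cc(OCc2ccc(OC)cc2)c(CCO)c(B2OC(C)(C)C(C)(C)O2)c1 | intermediate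
10 | geraniol, (2E)-3,7-dimethylocta-2,6-dien-1-ol | CC(C)=CCC/C(C)=C/CO | starting material
11 | (S)-citronellol, (3S)-3,7-dimethyloct-6-en-1-ol | OCC[C@@H](C)CCC=C(C)C | intermediate
12 | (S)-citronellal, (3S)-3,7-dimethyloct-6-enal | O=CC[C@@H](C)CCC=C(C)C | intermediate
13 | (4S)-1-methoxy-4,8-dimethylnona-1,7-diene (E/Z mixture) | COC=CC[C@@H](C)CCC=C(C)C | intermediate
14 | (4S)-4,8-dimethylnon-7-enal | O=CCC[C@@H](C)CCC=C(C)C | intermediate
15 | trimethyl{[(4S)-4,8-dimethylnona-1,7-dien-1-yl]oxy}silane (E/Z mixture) | C[Si](C)(C)OC=CC[C@@H](C)CCC=C(C)C | intermediate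
16 | (2E,4S)-4,8-dimethylnona-2,7-dienal | O=C/C=C/[C@@H](C)CCC=C(C)C | intermediate
17 | methyl 3-[(3S,4S)-4,8-dimethyl-1-oxonon-7-en-3-yl]-4-(2-hydroxyethyl)-5-[(4-methoxybenzyl)oxy]benzoate | O=CC[C@@H]([C@@H](C)CCC=C(C)C)c1cc(C(=O)OC)cc(OCc2ccc(OC)cc2)c1CCO | intermediate
18 | methyl 3-[(3S,4S)-4,8-dimethyl-1-oxonon-7-en-3-yl]-5-[(4-methoxybenzyl)oxy]-4-(2-oxoethyl)benzoate | O=CC[C@@H]([C@@H](C)CCC=C(C)C)c1cc(C(=O)OC)cc(OCc2ccc(OC)cc2)c1CC=O | intermediate (not isolated)
19 | methyl (4S)-1-formyl-8-[(4-methoxybenzyl)oxy]-4-[(2S)-6-methylhept-5-en-2-yl]-3,4-dihydronaphthalene-6-carboxylate | O=CC1=CC[C@@H]([C@@H](C)CCC=C(C)C)c2cc(C(=O)OC)cc(OCc3ccc(OC)cc3)c21 | intermediate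
20 | methyl (4S)-8-[(4-methoxybenzyl)oxy]-4-[(2S)-6-methylhept-5-en-2-yl]-1-{[(triethylsilyl)oxy]methylidene}-1,2,3,4-tetrahydronaphthalene-6-carboxylate | CC[Si](CC)(CC)OC=C1CC[C@@H]([C@@H](C)CCC=C(C)C)c2cc(C(=O)OC)cc(OCc3ccc(OC)cc3)c21 | intermediate (not isolated)
21 | methyl (1S,4S)-1-formyl-8-[(4-methoxybenzyl)oxy]-4-[(2S)-6-methylhept-5-en-2-yl]-1,2,3,4-tetrahydronaphthalene-6-carboxylate (cis) | O=C[C@H]1CC[C@@H]([C@@H](C)CCC=C(C)C)c2cc(C(=O)OC)cc(OCc3ccc(OC)cc3)c21 | intermediate (not isolated)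
22 | methyl (1R,4S)-1-formyl-8-[(4-methoxybenzyl)oxy]-4-[(2S)-6-methylhept-5-en-2-yl]-1,2,3,4-tetrahydronaphthalene-6-carboxylate (trans) | O=C[C@@H]1CC[C@@H]([C@@H](C)CCC=C(C)C)c2cc(C(=O)OC)cc(OCc3ccc(OC)cc3)c21 | intermediate (not isolated)
23 | methyl (1R,4S)-1-(hydroxymethyl)-8-[(4-methoxybenzyl)oxy]-4-[(2S)-6-methylhept-5-en-2-yl]-1,2,3,4-tetrahydronaphthalene-6-carboxylate | OC[C@@H]1CC[C@@H]([C@@H](C)CCC=C(C)C)c2cc(C(=O)OC)cc(OCc3ccc(OC)cc3)c21 | intermediate
24 | (1R,4S)-1-(hydroxymethyl)-8-[(4-methoxybenzyl)oxy]-4-[(2S)-6-methylhept-5-en-2-yl]-1,2,3,4-tetrahydronaphthalene-6-carboxylic acid | OC[C@@H]1CC[C@@H]([C@@H](C)CCC=C(C)C)c2cc(C(=O)O)cc(OCc3ccc(OC)cc3)c21 | intermediate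
25 | acetic (1R,4S)-1-(acetoxymethyl)-8-[(4-methoxybenzyl)oxy]-4-[(2S)-6-methylhept-5-en-2-yl]-1,2,3,4-tetrahydronaphthalene-6-carboxylic anhydride | CC(=O)OC[C@@H]1CC[C@@H]([C@@H](C)CCC=C(C)C)c2cc(C(=O)OC(C)=O)cc(OCc3ccc(OC)cc3)c21 | intermediate (not isolated)
26 | (1R,4S)-1-(acetoxymethyl)-8-[(4-methoxybenzyl)oxy]-4-[(2S)-6-methylhept-5-en-2-yl]-1,2,3,4-tetrahydronaphthalene-6-carboxylic acid | CC(=O)OC[C@@H]1CC[C@@H]([C@@H](C)CCC=C(C)C)c2cc(C(=O)O)cc(OCc3ccc(OC)cc3)c21 | intermediate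
27 | [(1R,4S)-6-carboxy-8-hydroxy-4-[(2S)-6-methylhept-5-en-2-yl]-1,2,3,4-tetrahydronaphthalen-1-yl]methyl acetate | CC(=O)OC[C@@H]1CC[C@@H]([C@@H](C)CCC=C(C)C)c2cc(C(=O)O)cc(O)c21 | target

## Totals and risks

Total step count: 18. Longest linear sequence: 12 steps (1 → 27 through steps 1–6 and 13–18; the geraniol branch, steps 7–12 then 13–18, is equally long).

**Step 13 (Rh 1,4-addition).** An ortho-substituted arylboronate meets an enal that is branched next to the reacting carbon and whose γ-stereocentre is base-sensitive, so slow addition, protodeboronation or γ-epimerisation are possible. The fallback sets out from 16 and 9 and returns at 17. Enal 16 is reduced (NaBH4, CeCl3, MeOH) to (2E,4S)-4,8-dimethylnona-2,7-dien-1-ol F1. Boronate 9 is cleaved (NaIO4, NH4OAc, acetone/H2O) to the boronic acid, which is obtained as its cyclic hemiester methyl 1-hydroxy-5-[(4-methoxybenzyl)oxy]-3,4-dihydro-1H-2,1-benzoxaborinine-7-carboxylate F2. The two are joined in an enantioselective redox-relay oxidative Heck reaction (Pd(MeCN)2(OTs)2, Cu(OTf)2, chiral pyridine-oxazoline ligand, O2, DMF, rt). The aryl group adds to the alkene carbon remote from the hydroxyl, palladium walks to the carbinol carbon and leaves as the aldehyde, which gives 17 without any base or enal.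

**Step 14 (dialdehyde aldol condensation).** The arylacetaldehyde is labile, and the alternative aldol mode (side-chain aldehyde as donor) would give a regioisomeric ring. The fallback sets out from 17 and returns at 19. The side-chain aldehyde is masked (HC(OMe)3, PPTS, MeOH) as methyl 3-[(3S,4S)-1,1-dimethoxy-4,8-dimethylnon-7-en-3-yl]-4-(2-hydroxyethyl)-5-[(4-methoxybenzyl)oxy]benzoate F3. Dess–Martin oxidation gives the corresponding 4-(2-oxoethyl) arylacetaldehyde F4, now the only enolisable aldehyde. TMSOTf/Et3N converts it into the 4-[2-(trimethylsilyloxy)ethenyl] silyl enol ether F5. Catalytic TMSOTf (CH2Cl2, −78 °C) then triggers an intramolecular Mukaiyama aldol addition onto the acetal, giving methyl (4S)-1-formyl-2-methoxy-8-[(4-methoxybenzyl)oxy]-4-[(2S)-6-methylhept-5-en-2-yl]-1,2,3,4-tetrahydronaphthalene-6-carboxylate F6. DBU eliminates methanol (E1cB) to give 19 with the donor carbon fixed by construction.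

**Step 15 (trans selectivity at C1).** The equilibrium may favour the trans aldehyde only modestly (about 5:1 or less), and kinetic protonation favours cis. The fallback sets out from the equilibrating aldehydes 21/22 (worked up crude after the K2CO3/MeOH stage) and returns at 23. NaBH4 is replaced by a catalyst-controlled dynamic kinetic resolution: asymmetric hydrogenation of the rapidly epimerising α-aryl aldehyde with a Noyori-type RuCl2(xylBINAP)(DAIPEN) catalyst (both antipodes screened), KOtBu (2 mol %), H2, iPrOH/THF, rt. Only the (1R) epimer is reduced, while the alkene and the ester are left alone, so the catalyst rather than the equilibrium ratio sets C1. No new compound is made.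

## Further compounds

F1 | step 13 | (2E,4S)-4,8-dimethylnona-2,7-dien-1-ol | OC/C=C/[C@@H](C)CCC=C(C)C
F2 | step 13 | methyl 1-hydroxy-5-[(4-methoxybenzyl)oxy]-3,4-dihydro-1H-2,1-benzoxaborinine-7-carboxylate | COC(=O)c1cc(OCc2ccc(OC)cc2)c2CCOB(O)c2c1
F3 | step 14 | methyl 3-[(3S,4S)-1,1-dimethoxy-4,8-dimethylnon-7-en-3-yl]-4-(2-hydroxyethyl)-5-[(4-methoxybenzyl)oxy]benzoate | COC(OC)C[C@@H]([C@@H](C)CCC=C(C)C)c1cc(C(=O)OC)cc(OCc2ccc(OC)cc2)c1CCO
F4 | step 14 | methyl 3-[(3S,4S)-1,1-dimethoxy-4,8-dimethylnon-7-en-3-yl]-5-[(4-methoxybenzyl)oxy]-4-(2-oxoethyl)benzoate | COC(OC)C[C@@H]([C@@H](C)CCC=C(C)C)c1cc(C(=O)OC)cc(OCc2ccc(OC)cc2)c1CC=O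
F5 | step 14 | methyl 3-[(3S,4S)-1,1-dimethoxy-4,8-dimethylnon-7-en-3-yl]-5-[(4-methoxybenzyl)oxy]-4-[2-(trimethylsilyloxy)ethenyl]benzoate | COC(OC)C[C@@H]([C@@H](C)CCC=C(C)C)c1cc(C(=O)OC)cc(OCc2ccc(OC)cc2)c1C=CO[Si](C)(C)C
F6 | step 14 | methyl (4S)-1-formyl-2-methoxy-8-[(4-methoxybenzyl)oxy]-4-[(2S)-6-methylhept-5-en-2-yl]-1,2,3,4-tetrahydronaphthalene-6-carboxylate (C1/C2 isomer mixture) | O=CC1C(OC)C[C@@H]([C@@H](C)CCC=C(C)C)c2cc(C(=O)OC)cc(OCc3ccc(OC)cc3)c21
F0 | step 15 | none | none
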